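# Proposed synthesis of (S)-CNP0208927.1 by an ortho-quinone methide [4+2] annulation

## Analysis of the target

The target is a flavanone in three parts. Ring A is a hexasubstituted benzene with a hydroxyl at C5, methyl groups at C6 and C8 and a methoxy group at C7. Ring C is the dihydropyranone fused to ring A through O1–C8a and C4–C4a. Ring B is a 2-methoxy-1,4-benzoquinone bonded to C2 through the quinone carbon that lies next to one carbonyl and para to the methoxy-bearing carbon.

C2 is the only stereocentre and is S (O1 > ring B carbon > C3 > H), so nothing else in the molecule can relay or repair its configuration. C2 is both a benzylic-type ether carbon and β to the C4 ketone. Base opens ring C by a retro-oxa-Michael reaction to an achiral 2'-hydroxychalcone, and strong acid can ionise C2–O1, so either racemises the compound.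

The methoxyquinone is a vinylogous ester, a Michael acceptor and an oxidant. It will not tolerate organometallic, reducing, strongly basic or Lewis acidic steps and must appear last. The C5 hydroxyl is chelated to the C4 carbonyl, which makes it the least reactive phenol and gives a handle for selective deprotection.

The difficulties are therefore a single labile stereocentre, a fully substituted ring A whose three oxygens (free OH, OMe, ring O) must be told apart, and the timing of the quinone. The route rests on ring C being a pyran fused to an electron-rich phenol. O1, C8a, C4a and C4 are the four atoms of a ring A ortho-quinone methide and C2=C3 is a styrene, so O1–C2 and C3–C4 can form in one [4+2] event that also creates C2.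

## Retrosynthetic reasoning

**15 ⇒ 14.** The quinone is removed first. One carbonyl oxygen of 15 is the former ring B phenol oxygen and the other is a new C–O bond at the ring carbon para to it. This puts the most fragile group at the very end and asks only for a phenol-to-para-quinone oxidation (Teuber type) near neutral pH. In 14 the para position of the ring B phenol is free, while the ring A phenol is chelated and sits on a ring with no free position, so the oxidation should choose ring B.

**14 ⇒ 13.** The O–CH3 bond at C5 and the O–benzyl bond on ring B are cut. Both phenols stay masked through the acid and oxidation steps before this point. A boron trihalide can remove both groups in one operation. The C4 carbonyl directs it to the C5 methoxy group through a six-membered chelate, which the C7 and ring B methoxy groups cannot form.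

**13 ⇒ 12 ⇒ 11.** These are changes of oxidation level at C4 only: ketone from carbinol, carbinol from methyl ether. The ring-forming step delivers C4 as an ether, one level below the ketone. The price is two steps. The gain is that the C4 stereocentre of 11 is erased, so only C2 has to be controlled.

**11 ⇒ 5 + 7 + 8 (via 9 and 10).** O1–C2 and C3–C4 are cut together. This is the natural place because ring C hangs on ring A by exactly O1 and C4, and the fragment O1–C8a–C4a–C4 at the aldehyde oxidation level is the ortho-quinone methide 10. Compound 10 is reached from salicylaldehyde 5 and orthoformate 8 through acetal 9. The C2=C3 unit is styrene 7, which brings ring B complete. The cut is convergent, gives two halves of similar size, closes ring C and creates C2 in one step. The forward reaction must secure the orientation (styrene terminus to C4, oxygen to the benzylic carbon) and the absolute configuration at C2, which a chiral Brønsted acid has to supply.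

**7 ⇒ 6.** The vinyl C=C bond is cut back to the aldehyde by a Wittig methylenation. Compound 6 is a catalogue aldehyde that already has the ring B oxygens in place, with the future quinone oxygen masked as a benzyl ether.

**5 ⇒ 4.** One O–CH3 bond ortho to the formyl group is cut. The two ortho methoxy groups of 4 are related by symmetry, so chelation-controlled removal of either gives the same phenol. This settles the problem of distinguishing the three ring A oxygens without any regiochemical choice.

**4 ⇒ 3.** The C–CHO bond is cut. Compound 3 has a single unsubstituted ring position, so electrophilic formylation can go nowhere else.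

**3 ⇒ 1 (via 2).** One C–CH3 bond is cut. In 1 the two ring C–H bonds each lie between two methoxy groups and are equivalent, so directed metalation to 2 and methylation is unambiguous. Compound 1 is a commercial arene.

## Alternatives that were turned down

**Alternative 1: natural flavanone as chiral pool, with late double C-methylation of ring A.**

- Disconnection: the C6–CH3 and C8–CH3 bonds. Ring C, ring B and the C2 centre are bought intact as (S)-hesperetin A1.
- Forward: A1 is 7-O-methylated, 3'-O-acetylated and iodinated at C6 and C8 to diiodide A2. Twofold Stille coupling with Sn(CH3)4 under zerovalent palladium catalysis (Pd(PPh3)4) gives A3. Deacetylation of A3 gives 14, and the same final oxidation follows.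
- For: it is the shortest plan, about six steps against nine. It needs no enantioselective reaction, and ring B arrives with the right oxygen pattern. On step count and on the origin of the stereocentre it is stronger than the chosen route.
- Against: the optical purity of commercial A1 is not assured, because 5,7-dihydroxyflavanones epimerise at C2 through the chalcone whenever a phenolate is formed. The 7-O-methylation (base) and the Stille coupling (heat, often fluoride or copper additives) expose the intact flavanone to exactly such conditions. The coupling must transfer methyl, the slowest group on tin, twice, to two positions each flanked by two oxygen substituents and next to a free chelated hydroxyl. Protodeiodination would give mono-methyl congeners that are very hard to separate from A3. Stoichiometric organotin is a further burden.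
- Comparison: the chosen route gives an unambiguous ring A built by symmetry before the heterocycle exists. C2 is created in the laboratory under acidic conditions, so its purity does not depend on a supplier, and no basic or hot metal-catalysed step acts on a flavanone.

**Alternative 2: aryne insertion–acylation with a chiral β-hydroxy ester.**

- Disconnection: O1–C8a and C4–C4a, the two bonds from ring A to ring C.
- Forward: CsF converts silyl triflate A4 into aryne A5. The secondary alkoxide of hydroxy ester A6 adds at C8a, and the aryl anion formed at C4a attacks the ester to close ring C as flavanone A7.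
- For: C4 arrives as the ketone, so no redox adjustment is needed. The stereocentre comes from a dependable reaction, asymmetric reduction of a β-keto ester. The polarity of A5 is right, since a nucleophile prefers the aryne carbon remote from the C5 methoxy group and leaves the anion next to it. On these three points it is stronger than the chosen route.
- Against: A4 is a hexasubstituted benzene that needs a long synthesis of its own. The C8 methyl group flanks the carbon that a bulky secondary alkoxide must attack. Under fluoride, the alkoxide of A6 can undergo retro-aldol cleavage or dehydration to a cinnamate. A7 is formed as a flavanone in a basic medium, the very conditions that open ring C and racemise C2. Ring B of A7 is a 2,4,5-trimethoxyphenyl group, so the quinone must come from oxidative demethylation with (NH4)2Ce(NO3)6. That has to be done either beside the free ring A phenol or before the peri demethylation, which then needs a Lewis acid beside a methoxyquinone.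
- Comparison: the chosen route offers a ring A partner made in three steps, ring closure under acid where the new C2 centre is not base-labile, and a ring B whose oxidation needs only a phenol.

**Alternative 3: ring-closing metathesis of an enol ether to form C3–C4.**

- Disconnection: the C3=C4 bond of the enol form of the ketone, with O1–C2 already in place as an aryl ether.
- Forward: the second-generation Grubbs catalyst joins the C2 vinyl group and the silyl enol ether of diene A8, with loss of the two terminal methylene groups as a volatile alkene. This gives 4-silyloxy-2H-chromene A9, and desilylation of A9 gives 13.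
- For: C4 is at the ketone level at once, and the ring closure is neutral. C2 could be set beforehand by an established asymmetric reduction or vinylation. If the ether could be made without loss of configuration, this plan would not depend on an untested enantioselective step, and on that point it is stronger.
- Against: the difficulty moves into the O1–C2 bond of A8. It joins a di-ortho-substituted, acyl-chelated phenol to a secondary carbinol carbon that is both allylic and para-methoxybenzylic. A Mitsunobu or related substitution at such a centre tends towards ionisation and allylic transposition, and so to loss of configuration and regiochemistry. The same ether can ionise later. Ruthenium hydride species formed during a slow metathesis can move the allyl double bond into conjugation with oxygen, which destroys C2. The metathesis itself must give a trisubstituted, oxygenated alkene beside a hexasubstituted ring. The route is also longer, at about eleven steps.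
- Comparison: the chosen route makes O1–C2 and C3–C4 in one operation and needs no separate etherification at the most ionisable carbon of the molecule.

Key step: step 5

## Route

Assumption: the sense of induction of the chiral acid in step 5 cannot be predicted with confidence. The enantiomer to be used is the one that favours the (2S) series.

Step 1
Reactants: 1 2,4,6-trimethoxytoluene
Product: 3 1,3,5-trimethoxy-2,4-dimethylbenzene, via aryllithium 2 (not isolated)
Conditions: n-BuLi, TMEDA, THF, 0 °C to rt; then MeI, −78 °C to rt
Reagents that add atoms: iodomethane, CI
Why: Directed ortho-metalation: each of the two equivalent ring C–H bonds of 1 lies between two methoxy groups and is far more acidic than the benzylic methyl group, so a single aryllithium 2 forms and is methylated by SN2 attack on MeI.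

Step 2
Reactants: 3 1,3,5-trimethoxy-2,4-dimethylbenzene
Product: 4 2,4,6-trimethoxy-3,5-dimethylbenzaldehyde
Conditions: Cl2CHOMe, TiCl4, CH2Cl2, −78 to 0 °C; then H2O
Reagents that add atoms: dichloromethyl methyl ether, COC(Cl)Cl (formyl carbon); water, O (formyl oxygen, on hydrolytic work-up)
Why: Rieche formylation, an electrophilic aromatic substitution that tolerates flanking substituents; 3 has one free ring position only, activated by two ortho and one para methoxy groups, so there is no regiochemical choice.

Step 3
Reactants: 4 2,4,6-trimethoxy-3,5-dimethylbenzaldehyde
Product: 5 2-hydroxy-4,6-dimethoxy-3,5-dimethylbenzaldehyde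
Conditions: BCl3 (1.1 equiv), CH2Cl2, −78 to 0 °C; then H2O
Reagents that add atoms: none
Why: Chelation-controlled O-demethylation: boron bridges the carbonyl oxygen and an ortho methoxy oxygen in a six-membered chelate and chloride removes that methyl group, which the para methoxy group cannot match. The two ortho methoxy groups of 4 are symmetry-equivalent, so only one phenol can form, and one equivalent of BCl3 stops the reaction after the first cleavage.

Step 4
Reactants: 6 3-benzyloxy-4-methoxybenzaldehyde
Product: 7 3-benzyloxy-4-methoxystyrene
Conditions: Ph3PCH3Br, KOtBu, THF, 0 °C to rt
Reagents that add atoms: methyltriphenylphosphonium bromide, C[P+](c1ccccc1)(c1ccccc1)c1ccccc1.[Br-]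
Why: Wittig methylenation of an aromatic aldehyde with the unstabilised ylide; the benzyl and methyl ethers are inert to the base.

Step 5
Reactants: 5 2-hydroxy-4,6-dimethoxy-3,5-dimethylbenzaldehyde; 7 3-benzyloxy-4-methoxystyrene; 8 trimethyl orthoformate
Product: 11 (2S,4S)-2-(3-benzyloxy-4-methoxyphenyl)-4,5,7-trimethoxy-6,8-dimethylchroman (2,4-cis), via dimethyl acetal 9 (not isolated), via ortho-quinone methide 10 (not isolated)
Conditions: 8 (3 equiv), 3,3'-bis(2,4,6-triisopropylphenyl)-1,1'-binaphthyl-2,2'-diyl hydrogen phosphate (10 mol%, enantiomer giving the 2S,4S chroman), toluene, rt; then 7 (1.5 equiv), −30 °C; Et3N quench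
Reagents that add atoms: none
Why: Proposed new method: the acid-catalysed annulation of salicylaldehydes, orthoformates and styrenes to 2,4-cis-4-alkoxyflavans is known in racemic form, and chiral Brønsted acids are known to control [4+2] reactions of ortho-quinone methides and of salicylaldehyde-acetal-derived oxocarbenium ions with vinyl ethers and tethered alkenes, but not with a simple styrene, so the enantioselective intermolecular case is the new element. The acid first exchanges 5 with 8 to acetal 9 and then ionises 9 with loss of methanol to the 4-methoxy ortho-quinone methide 10, which reacts as its O-protonated oxocarbenium form paired with the chiral phosphate. The terminal carbon of styrene 7 attacks the exocyclic carbon (future C4) and the ring A oxygen collapses onto the para-methoxybenzylic carbon (future C2), an inverse-demand hetero-[4+2] closure of ring C that is concerted but asynchronous or, in the stepwise limit, a Prins-type addition followed by 6-exo-trig capture of the benzylic cation by oxygen. Regiochemistry follows polarity, since only this orientation puts the developing positive charge on the carbon stabilised by the 4-methoxyphenyl ring. The phosphate is held by a hydrogen bond to the ring A hydroxyl and by ion pairing with the oxocarbenium carbon, so its 3,3'-aryl groups shield one face of C4; C2 is then fixed relative to C4 in the ring closure, the cis isomer with both substituents pseudo-equatorial being preferred, so the catalyst sets the absolute configuration at C2 by way of C4. Chemoselectivity requires the acid to ionise the acetal and not to protonate the styrene, which the three donor oxygens of ring A secure by making ionisation easy for a weak acid at low temperature. Low temperature and the basic quench keep 11 from ionising again at C4 or at C2.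

Step 6
Reactants: 11 (2S,4S)-2-(3-benzyloxy-4-methoxyphenyl)-4,5,7-trimethoxy-6,8-dimethylchroman
Product: 12 (2S)-2-(3-benzyloxy-4-methoxyphenyl)-5,7-dimethoxy-6,8-dimethylchroman-4-ol (mixture of C4 epimers)
Conditions: p-TsOH·H2O (10 mol%), THF/H2O (3:1), rt
Reagents that add atoms: water, O
Why: SN1 solvolysis of a benzylic methyl ether: the C4 cation is stabilised by O1 and the two methoxy groups of ring A, so dilute acid should ionise this ether alone and the large excess of water traps the cation. Both C4 epimers are acceptable because this centre is oxidised in the next step, and C2 takes no part.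

Step 7
Reactants: 12 (2S)-2-(3-benzyloxy-4-methoxyphenyl)-5,7-dimethoxy-6,8-dimethylchroman-4-ol
Product: 13 (S)-2-(3-benzyloxy-4-methoxyphenyl)-5,7-dimethoxy-6,8-dimethylchroman-4-one
Conditions: Dess–Martin periodinane, pyridine, CH2Cl2, 0 °C to rt
Reagents that add atoms: none
Why: Dess–Martin oxidation of a secondary benzylic alcohol to the aryl ketone; pyridine buffering keeps the ionisable carbinol from losing water, both C4 epimers converge on one ketone, and C2 is untouched.

Step 8
Reactants: 13 (S)-2-(3-benzyloxy-4-methoxyphenyl)-5,7-dimethoxy-6,8-dimethylchroman-4-one
Product: 14 (S)-5-hydroxy-2-(3-hydroxy-4-methoxyphenyl)-7-methoxy-6,8-dimethylchroman-4-one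
Conditions: BCl3 (4 equiv), pentamethylbenzene (3 equiv), CH2Cl2, −78 to 0 °C; then H2O
Reagents that add atoms: none
Why: Lewis-acid ether cleavage: BCl3 removes the benzyl group at low temperature, the benzyl cation being trapped by pentamethylbenzene in a Friedel–Crafts reaction, and cleaves the 5-methoxy group through the six-membered boron chelate with the C4 carbonyl. The 7-methoxy and ring B methoxy groups have no such chelate and should survive at or below 0 °C.

Step 9
Reactants: 14 (S)-5-hydroxy-2-(3-hydroxy-4-methoxyphenyl)-7-methoxy-6,8-dimethylchroman-4-one
Product: 15 2-[(2S)-5-hydroxy-7-methoxy-6,8-dimethyl-4-oxochroman-2-yl]-5-methoxy-1,4-benzoquinone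
Conditions: (KSO3)2NO (2.5 equiv), KH2PO4 buffer (pH 6), acetone/H2O, 0 °C to rt
Reagents that add atoms: potassium nitrosodisulfonate (Fremy's salt), [K+].[K+].[O]N(S(=O)(=O)[O-])S(=O)(=O)[O-]
Why: Teuber oxidation: one nitroxyl radical abstracts the ring B phenolic hydrogen and a second adds at the free para carbon, which collapses to the para-quinone and leaves the methoxy group where the target has it. The ring A hydroxyl is hydrogen-bonded to the C4 carbonyl and sits on a fully substituted ring, so it should not compete, and the buffer near pH 6 avoids base-induced opening of ring C at C2.

## Compound list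

1 | 2,4,6-trimethoxytoluene | Cc1c(OC)cc(OC)cc1OC | starting material
2 | 3-lithio-2,4,6-trimethoxytoluene | [Li]c1c(OC)cc(OC)c(C)c1OC | intermediate (not isolated)
3 | 1,3,5-trimethoxy-2,4-dimethylbenzene | Cc1c(OC)cc(OC)c(C)c1OC | intermediate
4 | 2,4,6-trimethoxy-3,5-dimethylbenzaldehyde | O=Cc1c(OC)c(C)c(OC)c(C)c1OC | intermediate
5 | 2-hydroxy-4,6-dimethoxy-3,5-dimethylbenzaldehyde | O=Cc1c(O)c(C)c(OC)c(C)c1OC | intermediate
6 | 3-benzyloxy-4-methoxybenzaldehyde | COc1ccc(C=O)cc1OCc1ccccc1 | starting material
7 | 3-benzyloxy-4-methoxystyrene | COc1ccc(C=C)cc1OCc1ccccc1 | intermediate
8 | trimethyl orthoformate | COC(OC)OC | starting material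
9 | 2-(dimethoxymethyl)-3,5-dimethoxy-4,6-dimethylphenol | COC(OC)c1c(O)c(C)c(OC)c(C)c1OC | intermediate (not isolated)
10 | 3,5-dimethoxy-6-(methoxymethylidene)-2,4-dimethylcyclohexa-2,4-dien-1-one (4-methoxy ortho-quinone methide; geometry of the exocyclic C=C not fixed; reacts as its O-protonated oxocarbenium form) | O=C1C(C)=C(OC)C(C)=C(OC)C1=COC | intermediate (not isolated)
11 | (2S,4S)-2-(3-benzyloxy-4-methoxyphenyl)-4,5,7-trimethoxy-6,8-dimethylchroman (2,4-cis) | COc1ccc(cc1OCc1ccccc1)[C@@H]2C[C@H](OC)c3c(OC)c(C)c(OC)c(C)c3O2 | intermediate
12 | (2S)-2-(3-benzyloxy-4-methoxyphenyl)-5,7-dimethoxy-6,8-dimethylchroman-4-ol (both C4 epimers; C4 left undefined) | COc1ccc(cc1OCc1ccccc1)[C@@H]2CC(O)c3c(OC)c(C)c(OC)c(C)c3O2 | intermediate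
13 | (S)-2-(3-benzyloxy-4-methoxyphenyl)-5,7-dimethoxy-6,8-dimethylchroman-4-one | COc1ccc(cc1OCc1ccccc1)[C@@H]2CC(=O)c3c(OC)c(C)c(OC)c(C)c3O2 | intermediate
14 | (S)-5-hydroxy-2-(3-hydroxy-4-methoxyphenyl)-7-methoxy-6,8-dimethylchroman-4-one | COc1ccc(cc1O)[C@@H]2CC(=O)c3c(O)c(C)c(OC)c(C)c3O2 | intermediate
15 | 2-[(2S)-5-hydroxy-7-methoxy-6,8-dimethyl-4-oxochroman-2-yl]-5-methoxy-1,4-benzoquinone | COC1=CC(=O)C([C@@H]2CC(=O)c3c(O)c(C)c(OC)c(C)c3O2)=CC1=O | target

## Step count and least certain steps

Total step count: 9. Longest linear sequence: 8 steps (steps 1, 2, 3, 5, 6, 7, 8, 9). The styrene branch (step 4) joins at step 5.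

**Step 5 (key step, proposed new method).**
- Most likely failure: poor facial selectivity at the oxocarbenium carbon. The styrene has no hydrogen-bond donor to tie it to the catalyst, so discrimination rests on the ion pair and on steric shielding alone.
- Second concern: acid-induced oligomerisation of the electron-rich styrene, and ionisation of the product at C4 followed by C2, which would wear down whatever selectivity was reached. A more acidic or more confined acid of the same family would be tried first.
- Fallback: this uses known chemistry and sets out from 5, 7 and 8. The annulation is run with an achiral acid (p-TsOH·H2O, toluene, 0 °C) to give racemic cis-2-(3-benzyloxy-4-methoxyphenyl)-4,5,7-trimethoxy-6,8-dimethylchroman F1. The conditions of steps 6 and 7 turn F1 into racemic 2-(3-benzyloxy-4-methoxyphenyl)-5,7-dimethoxy-6,8-dimethylchroman-4-ol F2 and then racemic 2-(3-benzyloxy-4-methoxyphenyl)-5,7-dimethoxy-6,8-dimethylchroman-4-one F3. F3 is resolved kinetically by asymmetric transfer hydrogenation (RuCl(p-cymene)[(R,R)-TsNCH(Ph)CH(Ph)NH2], HCO2H/Et3N, EtOAc, rt). The catalyst antipode is chosen so that the (R) ketone is the one reduced, expected for the (R,R) complex because it delivers 4R carbinols and the cis flavanol is the favoured diastereomer. The (S) ketone is left and is 13. The (R) ketone becomes (2R,4R)-2-(3-benzyloxy-4-methoxyphenyl)-5,7-dimethoxy-6,8-dimethylchroman-4-ol F4, which is removed by chromatography. The route is rejoined at 13, at the price of using at most half of the material.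

**Step 6.**
- Most likely failure: loss of a proton from the C4 cation to give the flav-3-ene instead of capture by water. Ionisation of the C2–O1 bond is also possible, since C2 is a para-methoxybenzylic ether carbon, and together with the scrambling at C4 it would erode the configuration at C2.
- Fallback: setting out from 11, DDQ (1.5 equiv) in CH2Cl2/pH 7 phosphate buffer at 0 °C abstracts hydride from C4, whose C–H bond is activated by ring A and by the methoxy oxygen. Water adds to the oxocarbenium ion and the hemiketal loses methanol to give ketone 13 directly, so neither free acid nor the carbinol is involved. This is the known oxidative cleavage of electron-rich benzylic ethers to carbonyl compounds. The route is rejoined at 13, step 7 is skipped, and no new compound is made (F0).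

**Step 8.**
- Most likely failure: over-demethylation at the 7-methoxy group, which is twisted out of the ring plane by its two methyl neighbours and therefore more basic, or at the ring B methoxy group next to the freed phenol. Opening of ring C in the boron-chelated flavanone to the chalcone is also possible and would racemise C2.
- Fallback: this separates the two deprotections and sets out from 13. Hydrogenolysis (H2, Pd/C, EtOAc, rt) removes only the benzyl group and gives (S)-2-(3-hydroxy-4-methoxyphenyl)-5,7-dimethoxy-6,8-dimethylchroman-4-one F5. MgI2·OEt2 in THF at 40 °C then removes the 5-methyl group alone, because only that oxygen can share a six-membered magnesium chelate with the C4 carbonyl, and iodide is a soft nucleophile that spares unchelated ethers. The route is rejoined at 14.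

**Step 9.**
- Most likely failure: competing hydrogen abstraction from the ring A phenol, or attack of the second radical at the methoxy-bearing ortho carbon instead of the free para carbon. Opening of ring C is also a risk if the medium drifts alkaline.
- Fallback: this replaces radical oxidation by the classical phenol, para-nitrosophenol, para-aminophenol, quinone sequence and sets out from 14. Nitrosation (NaNO2, aqueous HCl/EtOH, 0 °C) is an electrophilic substitution that ring A cannot undergo, since it has no free position. It takes place para to the ring B hydroxyl and gives (S)-5-hydroxy-2-(5-hydroxy-4-methoxy-2-nitrosophenyl)-7-methoxy-6,8-dimethylchroman-4-one F6. Na2S2O4 reduces F6 to (S)-2-(2-amino-5-hydroxy-4-methoxyphenyl)-5-hydroxy-7-methoxy-6,8-dimethylchroman-4-one F7. F7 is not stored but oxidised at once with aqueous FeCl3 in dilute acid, and the quinone imine hydrolyses to 15, where the route is rejoined.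

## Further compounds

F1 | step 5 | racemic cis-2-(3-benzyloxy-4-methoxyphenyl)-4,5,7-trimethoxy-6,8-dimethylchroman (both enantiomers) | COc1ccc(cc1OCc1ccccc1)[C@@H]2C[C@H](OC)c3c(OC)c(C)c(OC)c(C)c3O2.COc1ccc(cc1OCc1ccccc1)[C@H]2C[C@@H](OC)c3c(OC)c(C)c(OC)c(C)c3O2
F2 | step 5 | racemic 2-(3-benzyloxy-4-methoxyphenyl)-5,7-dimethoxy-6,8-dimethylchroman-4-ol (both C4 epimers; no configuration defined) | COc1ccc(cc1OCc1ccccc1)C2CC(O)c3c(OC)c(C)c(OC)c(C)c3O2
F3 | step 5 | racemic 2-(3-benzyloxy-4-methoxyphenyl)-5,7-dimethoxy-6,8-dimethylchroman-4-one (both enantiomers) | COc1ccc(cc1OCc1ccccc1)[C@@H]2CC(=O)c3c(OC)c(C)c(OC)c(C)c3O2.COc1ccc(cc1OCc1ccccc1)[C@H]2CC(=O)c3c(OC)c(C)c(OC)c(C)c3O2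
F4 | step 5 | (2R,4R)-2-(3-benzyloxy-4-methoxyphenyl)-5,7-dimethoxy-6,8-dimethylchroman-4-ol (2,4-cis) | COc1ccc(cc1OCc1ccccc1)[C@H]2C[C@@H](O)c3c(OC)c(C)c(OC)c(C)c3O2
F0 | step 6 | none | none
F5 | step 8 | (S)-2-(3-hydroxy-4-methoxyphenyl)-5,7-dimethoxy-6,8-dimethylchroman-4-one | COc1ccc(cc1O)[C@@H]2CC(=O)c3c(OC)c(C)c(OC)c(C)c3O2
F6 | step 9 | (S)-5-hydroxy-2-(5-hydroxy-4-methoxy-2-nitrosophenyl)-7-methoxy-6,8-dimethylchroman-4-one | COc1cc(N=O)c(cc1O)[C@@H]2CC(=O)c3c(O)c(C)c(OC)c(C)c3O2
F7 | step 9 | (S)-2-(2-amino-5-hydroxy-4-methoxyphenyl)-5-hydroxy-7-methoxy-6,8-dimethylchroman-4-one | COc1cc(N)c(cc1O)[C@@H]2CC(=O)c3c(O)c(C)c(OC)c(C)c3O2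
A1 | alternative 1 | (S)-hesperetin, (S)-5,7-dihydroxy-2-(3-hydroxy-4-methoxyphenyl)chroman-4-one | COc1ccc(cc1O)[C@@H]2CC(=O)c3c(O)cc(O)cc3O2
A2 | alternative 1 | (S)-3'-O-acetyl-6,8-diiodo-7-O-methylhesperetin | COc1ccc(cc1OC(C)=O)[C@@H]2CC(=O)c3c(O)c(I)c(OC)c(I)c3O2
A3 | alternative 1 | (S)-3'-O-acetyl-6,8-dimethyl-7-O-methylhesperetin | COc1ccc(cc1OC(C)=O)[C@@H]2CC(=O)c3c(O)c(C)c(OC)c(C)c3O2
A4 | alternative 2 | 3,5-dimethoxy-2,4-dimethyl-6-(trimethylsilyl)phenyl trifluoromethanesulfonate | C[Si](C)(C)c1c(OC)c(C)c(OC)c(C)c1OS(=O)(=O)C(F)(F)F
A5 | alternative 2 | 3,5-dimethoxy-4,6-dimethylbenzyne | CC1=C(OC)C(C)=C(OC)C#C1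
A6 | alternative 2 | methyl (S)-3-hydroxy-3-(2,4,5-trimethoxyphenyl)propanoate | COC(=O)C[C@H](O)c1cc(OC)c(OC)cc1OC
A7 | alternative 2 | (S)-5,7-dimethoxy-6,8-dimethyl-2-(2,4,5-trimethoxyphenyl)chroman-4-one | COc1cc(OC)c(cc1OC)[C@@H]2CC(=O)c3c(OC)c(C)c(OC)c(C)c3O2
A8 | alternative 3 | (S)-1-{2-[1-(3-benzyloxy-4-methoxyphenyl)prop-2-enyloxy]-4,6-dimethoxy-3,5-dimethylphenyl}-1-(tert-butyldimethylsilyloxy)ethene | C=C[C@H](Oc1c(C)c(OC)c(C)c(OC)c1C(=C)O[Si](C)(C)C(C)(C)C)c1ccc(OC)c(OCc2ccccc2)c1
A9 | alternative 3 | (S)-2-(3-benzyloxy-4-methoxyphenyl)-4-(tert-butyldimethylsilyloxy)-5,7-dimethoxy-6,8-dimethyl-2H-chromene | COc1ccc(cc1OCc1ccccc1)[C@@H]2C=C(O[Si](C)(C)C(C)(C)C)c3c(OC)c(C)c(OC)c(C)c3O2
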